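- Stop counting this flask in minutes and count it in half-lives of the electrophile, the time in which the electrophile still free falls to its half.

| flask | electrophile | free base | gas | remark | time |
|---|---|---|---|---|---|
| summer | 0.10 M (fed, over 12 s) | 1.7 equiv | 29 mM (held) | run made earlier |  |
| spring | 0.10 M (fed, over 12 s) | 3.2 equiv | 29 mM (held) | run made earlier |  |
| blue | 0.10 M (fed, over 12 s) | 2.40 equiv | 29 mM (held) |  | 4.0 min |
| violet | 0.10 M (fed, over 12 s) | 1.20 equiv | 29 mM (held) |  | 4.0 min |

| run | time / min | electrophile / % | product / % |
|---|---|---|---|
| summer | 0.167 | 83.0 | 0 |
| summer | 0.417 | 96.4 | 2.9 |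
| summer | 0.833 | 90.1 | 7.5 |
| summer | 1.33 | 82.1 | 14.2 |
| summer | 1.50 | 79.7 | 16.5 |
| summer | 2.00 | 72.3 | 22.2 |
| summer | 3.00 | 59.9 | 33.5 |
| spring | 0.167 | 82.4 | 0.1 |
| spring | 0.417 | 96.9 | 2.4 |
| spring | 0.833 | 91.1 | 7.9 |
| spring | 1.33 | 83.3 | 14.4 |
| spring | 1.50 | 80.7 | 16.9 |
| spring | 2.00 | 73.7 | 22.8 |
| spring | 3.00 | 61.3 | 34.1 |

(readings scatter by 0.3 percentage points)

- at the start none of the gas is in solution
- percentages count the whole charge, also what has not yet gone in
- what has gone from electrophile into another species counts as reacted, even if it can come back

- part of the electrophile that has reacted at the end, blue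
- part of the electrophile that has reacted at the end, violet
- what raising the equivalents of free base from its lowest to its highest value here does to the part of the electrophile that has reacted (changes below 5 percentage points count as none) (no change / it rises / it falls)

- The first way uses the electrophile readings after the feed: summer falls from 82.1% at 1.33 min to 59.9% at 3.00 min, which makes a half-life of 3.67 min, and spring gives 3.77 min.
- Counting on from the last reading to 4.0 min, summer has reacted 50.4% and spring 49.0%.
- The second way uses different readings: set summer's rise in product against its mean electrophile over the same stretch, and the half-life comes out at 4.26 min, longer than the first, and summer reaches 49.1%.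
- The product way is the one that cheats here: over that stretch summer's electrophile falls 22 percentage points while product rises 19 points, and whatever has gone into another species counts as reacted, so you keep the electrophile way.
- Going by equivalents between the two runs, blue's half-life of the electrophile is 3.72 min.
- My own reckoning on the same line gives blue 49.7% and violet 50.9%, a gap of 1.2 points, smaller than the 5 points that counts.
- The forecast says blue 49.9%, violet 51% and no change, on the ground that “Doubling the base therefore barely matters”.
- The flask gives blue 49.5% and violet 50.9%, a change of −1.4 points: no change.

    electrophile + nucleophile → acid set free + product (k = 0.125 M⁻¹ s⁻¹)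
    nucleophile + acid set free ⇌ protonated nucleophile, settled at all times (K = 2600 M⁻¹)
    acid set free + free base ⇌ salt of the base, settled at all times (K = 929 M⁻¹)
    2 electrophile → homo dimer (k = 6.89 × 10⁻⁵ M⁻¹ s⁻¹)
    electrophile + acid set free ⇌ idle adduct, settled at all times (K = 810 M⁻¹)
    gas ⇌ nucleophile, rate k6*(csat - [nucleophile]) (kL = 0.0362 s⁻¹)

- The equivalents are not what sets blue's answer, and violet still has 83.2% of its free base unbound. Blue's [nucleophile] stays nearly level, 0.0219 M at 2.00 min and 0.0235 M at 4.00 min, which is the pseudo-first-order picture. Part of why blue stands at 49.5% at the asked time is the slow crossing of gas over to nucleophile, acting together with the short run: with the slowness of that crossing taken away, and all else left as it is, blue reaches 60.4%. From blue's 50% at 4.00 min, 1.61 more half-lives leave 16.5%, and blue left until 10 min holds 17.4% electrophile.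

(All runs come from a simulation with constants of no real substance.)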